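(Readings and results are calculated for an exercise.)

Slowness shows here as a gap between two readings. In the winter run X has lost 57.0% by 15.0 min, yet Q stands at 4%. So I call P the charged X minus X and Q, a hidden intermediate, and treat the flask as a tank with a fill from X and a drain into Q.

| setting | dawn | winter | red | amber | teal | green | grey | violet |
|---|---|---|---|---|---|---|---|---|
| X | 0.26 M | 0.26 M | 0.26 M | 0.26 M | 0.26 M | 0.26 M | 0.26 M | 0.26 M |
| J | 1.05 equiv | 1.9 equiv | 1.05 equiv | 3.20 equiv | 1.05 equiv | 1.05 equiv | 1.05 equiv | 1.05 equiv |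
| L | 2.8 mol% | 7.5 mol% | 7.5 mol% | 7.5 mol% | 7.5 mol% | 2.5 mol% | 30 mol% | 5 mol% |
| G | 0.11 mol% | 0.11 mol% | 0.11 mol% | 0.08 mol% | 0.11 mol% | 0.04 mol% | 0.11 mol% | 0.2 mol% |
| temperature | 25 °C | 65 °C | 30 °C | 60 °C | 60 °C | 60 °C | 100 °C | 80 °C |
| remark | run made earlier | run made earlier |  |  |  |  |  |  |
| time |  |  | 2.0 h | 2.0 h | 2.0 h | 2.0 h | 2.0 h | 2.0 h |

dawn run (percent of the X charged)

| time / h | Q / % | X / % |
|---|---|---|
| 0.500 | 1 | 99 |
| 1.00 | 2 | 94 |
| 2.50 | 1 | 85 |
| 4.00 | 1 | 81 |
| 5.00 | 1 | 76 |
| 6.00 | 3 | 73 |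
| 8.00 | 5 | 64 |

winter run (percent of the X charged)

| time / min | Q / % | X / % |
|---|---|---|
| 15.0 | 4 | 43 |
| 30.0 | 8 | 28 |
| 50.0 | 16 | 25 |
| 60.0 | 19 | 24 |
| 80.0 | 25 | 21 |

(standard deviation of a reading: 2 percentage points)

- the flasks by amount of Q, in percent of the X charged, highest first, at 2.0 h (red / amber / teal / green / grey / violet)
- the amount of Q, in percent of the X charged of the flask you put first, at 2.0 h
- the amount of Q, in percent of the X charged of the flask you put last, at 2.0 h

Late in the winter run Q climbs steadily, and P at 60.0 min is 57.0%. The rate of Q over P is then: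

κ(winter) = 0.204 h⁻¹ / 57.0% = 0.358 h⁻¹

This drain constant κ, a pseudo-first-order constant read off scattered readings, is what I carry. Now I turn the settings one after the other.

I expect L to act on the fill. X falls faster in winter, but the temperature and J differ along with L, so the two runs don't part them, and I leave L out of κ.

J I guess enters κ in proportion, and G likewise, which is a guess too, since no earlier run changes G.

Temperature comes from the dawn run, where I take 0.5 of the last P as its mean:

κ(dawn) = Q / (0.5 P t) = 0.0403 h⁻¹

Per equivalent of J, winter exceeds dawn by a factor ρ = 4.91 over 40.0 K. This is a reading that rests on a Q of 5% with a scatter of 2 percentage points.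

Grey and violet share the same J, and for them my own reckoning gives:

κ(grey)/κ(violet) = (G ratio) × ρ^(ΔT/40.0 K) = 1.22

So I place grey ahead of violet, though ρ carries the scatter of that Q.

The forecast differs. It reads violet > grey > amber > teal > green > red, with 65% for the first flask and 2% for the last, and says violet “has double G and fast steps”.

The flasks come out as grey > violet > amber > teal > green > red, with grey at 53.9%, violet at 49.1% and red at 2.13%, so the forecast's top value stands 11 points above grey. In grey, Z, which is the pool P, still holds 31.4% at 2.00 h. My 1.22 is a ratio of drains, not of Q, whose ratio, grey to violet, is 1.10. Multiplied by the Z of grey over the 35.6% of violet, it reckons the rate of Q in grey at 2.00 h at 1.08 times that in violet.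

    X + L ⇌ L + Z (K = 2.80, k = 2.20 L mol⁻¹ min⁻¹, Ea = 68.0 kJ mol⁻¹, ΔH = −7.00 kJ mol⁻¹)
    J + G + Z → G + Q (k = 49.0 L² mol⁻² min⁻¹, Ea = 37.0 kJ mol⁻¹)
    J ⇌ E (K = 0.430, k = 0.0170 min⁻¹, Ea = 106 kJ mol⁻¹, ΔH = −28.0 kJ mol⁻¹)
    (constants at 60 °C)

Take the flask like red but with 4.20 equiv of J. Scaling from winter gives:

κ = 0.197 h⁻¹

With 0.5 of red's Z as the mean pool, Q comes to about 6.37%. The computed flask gives 7.61%.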